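Numbering (elemanolide convention): ring B = C5–C10; C10 carries CH3 (C14) and vinyl (C1=C2); C5 carries the acrylic acid C4(=C3)–C15; C7 carries C11(=C13)–C12, lactonised on O6; C8 carries the tiglate; α/β are the faces of ring B, the C10 methyl being β.
Enabling feature: in ring B the unit C9–C8(O)–C7 is an acetone α,α′-dianion whose two ends meet a carbinol carbon (C6) and a quaternary allylic carbon (C10). O6 can form a γ-lactone with either acrylate arm (C12 or C15), so C6 can be entered as a five-membered acyloxycarbenium ion held in a temporary C15 lactone.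
Disconnections: target ⇐ lactone switch on O6 (C15 acyl → C12 acyl) ⇐ tigloylation, two α-methylenations (C3, C13) and C8 reduction of a bicyclic keto lactone ⇐ [3+3] annulation (C6–C7 and C9–C10) of a lactol ether carrying an allylic acetate with a 2-silyloxyallylsilane.
The lactol ether ⇐ anti conjugate addition of a (Z)-alkenyl metal to (5R)-5-menthyloxyfuran-2(5H)-one; its acetal carbon is the only purchased stereocentre (menthol is released again), and C5 → C6 → C10 → C7 → C8 are relayed from it.
Ring order: temporary 15,6-γ-lactone (bought), ring B (key step), natural 12,6-γ-lactone by transacylation (last step).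
Key step: step 7

Remark: the enol silane reagent of step 6 is used as an E/Z mixture and drawn as the Z isomer; this geometry is lost in step 7.

Step 1
Reactants: 1 but-2-yn-1-ol
Product: 3 (Z)-3-iodobut-2-en-1-ol, via cyclic alkenylalanate 2 (not isolated)
Conditions: NaAlH2(OCH2CH2OMe)2, THF, 0 to 23 °C; then I2, −78 to 0 °C
Reagents that add atoms: iodine, II
Why: hydroxyl-directed trans-hydroalumination puts aluminium on C3 syn to the CH2O group in a five-membered alanate, and iodinolysis with retention should give the Z iodide (alkyne hydroalumination–iodination).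

Step 2
Reactants: 3 (Z)-3-iodobut-2-en-1-ol
Product: 4 tert-butyl{[(2Z)-3-iodobut-2-en-1-yl]oxy}dimethylsilane
Conditions: t-BuMe2SiCl, imidazole, CH2Cl2, 23 °C
Reagents that add atoms: tert-butyl(chloro)dimethylsilane, CC(C)(C)[Si](C)(C)Cl
Why: the primary alcohol is masked against the organomagnesium chemistry of step 3 (silyl ether formation).

Step 3
Reactants: 4 tert-butyl{[(2Z)-3-iodobut-2-en-1-yl]oxy}dimethylsilane; 5 (5R)-5-{[(1R,2S,5R)-5-methyl-2-(propan-2-yl)cyclohexyl]oxy}furan-2(5H)-one
Product: 7 (4S,5R)-4-[(2Z)-4-{[tert-butyl(dimethyl)silyl]oxy}but-2-en-2-yl]-5-{[(1R,2S,5R)-5-methyl-2-(propan-2-yl)cyclohexyl]oxy}oxolan-2-one (4,5-trans), via alkenylmagnesium chloride 6 (not isolated)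
Conditions: i-PrMgCl·LiCl, THF, 0 to 23 °C; then CuBr·SMe2 (10 mol %), 5, THF, −78 to −30 °C; aq NH4Cl
Reagents that add atoms: none
Why: iodine–magnesium exchange keeps the Z geometry, and the copper-catalysed 1,4-addition to the butenolide should occur anti to the menthyloxy group, which sets C5 (conjugate addition under substrate control).

Step 4
Reactants: 7 the silyl ether of step 3
Product: 9 (2Z)-3-[(2R,3S)-2-{[(1R,2S,5R)-5-methyl-2-(propan-2-yl)cyclohexyl]oxy}-5-oxooxolan-3-yl]but-2-en-1-yl acetate, via allylic alcohol 8 (not isolated)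
Conditions: Bu4NF, THF, 0 °C; then Ac2O, DMAP (cat.), 23 °C
Reagents that add atoms: acetic anhydride, CC(=O)OC(C)=O
Why: fluoride removes the silyl group and the alkoxide is acetylated in the same flask, which turns the allylic oxygen into the leaving group for step 7 (desilylation, then acylation).

Step 5
Reactants: 10 methyl 4-chloro-4-oxobutanoate; 11 (trimethylsilyl)methylmagnesium chloride
Product: 12 methyl 4-oxo-5-(trimethylsilyl)pentanoate
Conditions: CuI (5 mol %), THF, −78 °C
Reagents that add atoms: none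
Why: copper-catalysed acylation of the Grignard reagent by the acid chloride should stop at the ketone and leave the methyl ester untouched (ketone synthesis from an acid chloride).

Step 6
Reactants: 12 methyl 4-oxo-5-(trimethylsilyl)pentanoate
Product: 14 methyl (3Z)-4-[(trimethylsilyl)oxy]-5-(trimethylsilyl)pent-3-enoate, via lithium enolate 13 (not isolated)
Conditions: LiN(i-Pr)2, THF, −78 °C; then Me3SiCl, −78 to 0 °C
Reagents that add atoms: chlorotrimethylsilane, C[Si](C)(C)Cl
Why: kinetic deprotonation of the α-silyl ketone should occur at the unhindered ketone α-CH2 on the ester side (more acidic than the ester α-position), and O-silylation gives the 2-silyloxyallylsilane (kinetic enol silane formation).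

Step 7
Reactants: 9 the lactol ether with the allylic acetate; 14 the 2-silyloxyallylsilane
Product: 16 methyl 2-[(3aS,4S,7S,7aR)-4-ethenyl-4-methyl-2,6-dioxooctahydro-1-benzofuran-7-yl]acetate (5α-H, 6β-H, 7α-H, 10β-CH3; trans-fused 15,6-lactone), via enol silane 15 (not isolated)
Conditions: Me3SiOTf (0.3 equiv), CH2Cl2, −78 to 0 °C; then 1 M HCl, THF, 23 °C
Reagents that add atoms: none
Why: Proposed new method: catalytic Me3SiOTf ionises the menthyl acetal of 9 to a five-membered acyloxycarbenium ion at C6, C7 of 14 (at once the β-carbon of a silyl enol ether and the γ-carbon of an allylsilane) adds to it with loss of the C9 silyl group to give enol silane 15, and the regenerated Me3SiOTf then ionises the allylic acetate so that C9 of 15 captures the tertiary terminus C10 of the allyl cation and the ketone is released. The closest known reaction types are the Mukaiyama/Hosomi–Sakurai addition of 2-silyloxyallylsilanes (acetone α,α′-dianion equivalents) to two electrophiles in sequence and the SN1 alkylation of enol silanes by tertiary or allylic acetates, but their union into a [3+3] carbocyclisation on a lactol ether that carries an allylic acetate has not been shown. Ring B is closed by a 6-(enolendo)-exo-trig attack on the allyl cation through a chair that is trans-fused to the γ-lactone, the alternative attack at C2 requiring an eight-membered ring. C6 is set by attack anti to the C5 alkenyl group on the flat lactone oxocarbenium ion (C5 itself having been set anti to the menthyloxy group of 5), C10 by the chair in which the planar (Z)-allyl cation arm lies equatorial so that the methyl group becomes axial and β, and C7, α to the new ketone, by the acid equilibration to the equatorial β epimer. The step needs the acetal to ionise before the acetate and C7 to react before C9; the first should follow from the easier ionisation of the acyloxy acetal at −78 °C, the second from the fact that C9 stays sp3 and silyl-bearing until C7 has bonded.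

Step 8
Reactants: 16 the bicyclic keto lactone
Product: 18 methyl 2-[(3aS,4S,6R,7S,7aR)-4-ethenyl-4-methyl-2-oxo-6-[(triethylsilyl)oxy]octahydro-1-benzofuran-7-yl]acetate (8β-O), via lithium alkoxide 17 (not isolated)
Conditions: LiBH(s-Bu)3, THF, −78 °C; then Et3SiOTf, 2,6-lutidine, −78 to 0 °C
Reagents that add atoms: triethylsilyl trifluoromethanesulfonate, CC[Si](CC)(CC)OS(=O)(=O)C(F)(F)F
Why: the bulky hydride should attack the C8 ketone from the equatorial α side because the axial side is closed by the axial C10 methyl group, and the axial 8β-alkoxide is silylated before it can lactonise onto the C12 ester (substrate-controlled ketone reduction, then silylation).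

Step 9
Reactants: 18 the silyl ether of step 8
Product: 22 methyl 2-[(3aR,4S,6R,7S,7aR)-4-ethenyl-4-methyl-3-methylidene-2-oxo-6-[(triethylsilyl)oxy]octahydro-1-benzofuran-7-yl]prop-2-enoate, via dilithium bis-enolate 19 (not isolated), via bis-Mannich base 20 (not isolated), via bis-ammonium diiodide 21 (not isolated)
Conditions: LiN(i-Pr)2 (2.4 equiv), THF, −78 °C; [CH2=NMe2]I, −78 to 23 °C; then MeI, MeOH, 23 °C; then aq NaHCO3, CH2Cl2, 23 °C
Reagents that add atoms: N,N-dimethylmethyleneiminium iodide, C=[N+](C)C.[I-]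
Why: the lactone and ester enolates are aminomethylated, and exhaustive methylation followed by base-induced loss of trimethylamine should put both exocyclic methylene groups (C3 and C13) in place (Mannich reaction with Eschenmoser's salt, Hofmann-type elimination).

Step 10
Reactants: 22 the bis-methylene silyl ether
Product: 23 methyl 2-[(3aR,4S,6R,7R,7aR)-4-ethenyl-6-hydroxy-4-methyl-3-methylidene-2-oxooctahydro-1-benzofuran-7-yl]prop-2-enoate
Conditions: HF·pyridine, pyridine, THF, 0 °C
Reagents that add atoms: none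
Why: buffered fluoride should cleave the triethylsilyl ether without adding to either acrylate unit (desilylation).

Step 11
Reactants: 23 the 8β-alcohol
Product: 24 methyl 2-[(3aR,4S,6R,7R,7aR)-4-ethenyl-4-methyl-3-methylidene-6-{[(2E)-2-methylbut-2-enoyl]oxy}-2-oxooctahydro-1-benzofuran-7-yl]prop-2-enoate
Conditions: (E)-2-methylbut-2-enoyl chloride, Et3N, DMAP (cat.), CH2Cl2, 0 to 23 °C
Reagents that add atoms: (E)-2-methylbut-2-enoyl chloride, C/C=C(\C)C(=O)Cl
Why: acylation of the axial 8β-hydroxyl by the acid chloride under nucleophilic catalysis should outrun its lactonisation onto the conjugated C12 ester and keeps the E geometry of the tiglate (esterification).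

Step 12
Reactants: 24 the tiglate with the 15,6-lactone
Product: 27 2-[(3aR,4R,6S,7R,7aR)-6-ethenyl-6-methyl-3-methylidene-4-{[(2E)-2-methylbut-2-enoyl]oxy}-2-oxooctahydro-1-benzofuran-7-yl]prop-2-enoic acid (CNP0256928.1), via hydroxy carboxylate 25 (not isolated), via lithium carboxylate 26 (not isolated)
Conditions: LiOH (1.0 equiv), THF–H2O 3:1, 0 °C; then 1 M HCl to pH 3
Reagents that add atoms: lithium hydroxide, [Li+].[OH-]
Why: hydroxide should open the strained trans-fused 15,6-lactone to the C15 carboxylate, which cannot re-close under base, and the freed 6-alkoxide closes a five-membered lactone onto the neighbouring C12 methyl ester, so the acid is released and the natural lactone formed in one transacylation (saponification, intramolecular transesterification).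

Compound list
1 | but-2-yn-1-ol | CC#CCO | starting material
2 | sodium 2,2-bis(2-methoxyethoxy)-3-methyl-2,5-dihydro-1,2-oxaluminol-2-uide (cyclic alkenylalanate) | CC1=CCO[Al-]1(OCCOC)OCCOC.[Na+] | intermediate (not isolated)
3 | (Z)-3-iodobut-2-en-1-ol | C/C(I)=C/CO | intermediate
4 | tert-butyl{[(2Z)-3-iodobut-2-en-1-yl]oxy}dimethylsilane | C/C(I)=C/CO[Si](C)(C)C(C)(C)C | intermediate
5 | (5R)-5-{[(1R,2S,5R)-5-methyl-2-(propan-2-yl)cyclohexyl]oxy}furan-2(5H)-one | C[C@@H]1CC[C@H]([C@@H](C1)O[C@H]2C=CC(=O)O2)C(C)C | starting material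
6 | [(2Z)-4-{[tert-butyl(dimethyl)silyl]oxy}but-2-en-2-yl]magnesium chloride (LiCl complex) | C/C([Mg]Cl)=C/CO[Si](C)(C)C(C)(C)C | intermediate (not isolated)
7 | (4S,5R)-4-[(2Z)-4-{[tert-butyl(dimethyl)silyl]oxy}but-2-en-2-yl]-5-{[(1R,2S,5R)-5-methyl-2-(propan-2-yl)cyclohexyl]oxy}oxolan-2-one | C[C@@H]1CC[C@H]([C@@H](C1)O[C@@H]2OC(=O)C[C@H]2/C(C)=C\CO[Si](C)(C)C(C)(C)C)C(C)C | intermediate
8 | (4S,5R)-4-[(2Z)-4-hydroxybut-2-en-2-yl]-5-{[(1R,2S,5R)-5-methyl-2-(propan-2-yl)cyclohexyl]oxy}oxolan-2-one | C[C@@H]1CC[C@H]([C@@H](C1)O[C@@H]2OC(=O)C[C@H]2/C(C)=C\CO)C(C)C | intermediate (not isolated)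
9 | (2Z)-3-[(2R,3S)-2-{[(1R,2S,5R)-5-methyl-2-(propan-2-yl)cyclohexyl]oxy}-5-oxooxolan-3-yl]but-2-en-1-yl acetate | C[C@@H]1CC[C@H]([C@@H](C1)O[C@@H]2OC(=O)C[C@H]2/C(C)=C\COC(C)=O)C(C)C | intermediate
10 | methyl 4-chloro-4-oxobutanoate | COC(=O)CCC(Cl)=O | starting material
11 | (trimethylsilyl)methylmagnesium chloride | C[Si](C)(C)C[Mg]Cl | starting material
12 | methyl 4-oxo-5-(trimethylsilyl)pentanoate | COC(=O)CCC(=O)C[Si](C)(C)C | intermediate
13 | lithium (2Z)-5-methoxy-5-oxo-1-(trimethylsilyl)pent-2-en-2-olate | COC(=O)C/C=C(\[O-])C[Si](C)(C)C.[Li+] | intermediate (not isolated)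
14 | methyl (3Z)-4-[(trimethylsilyl)oxy]-5-(trimethylsilyl)pent-3-enoate | COC(=O)C/C=C(\O[Si](C)(C)C)C[Si](C)(C)C | intermediate
15 | methyl 3-{(2R,3S)-3-[(2Z)-4-(acetyloxy)but-2-en-2-yl]-5-oxooxolan-2-yl}-4-[(trimethylsilyl)oxy]pent-4-enoate (both C3 epimers) | COC(=O)CC([C@@H]1OC(=O)C[C@H]1/C(C)=C\COC(C)=O)C(=C)O[Si](C)(C)C | intermediate (not isolated)
16 | methyl 2-[(3aS,4S,7S,7aR)-4-ethenyl-4-methyl-2,6-dioxooctahydro-1-benzofuran-7-yl]acetate | C=C[C@]1(C)CC(=O)[C@@H](CC(=O)OC)[C@@H]2OC(=O)C[C@@H]12 | intermediate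
17 | lithium 8β-alkoxide from reduction of 16 | C=C[C@]1(C)C[C@@H]([O-])[C@@H](CC(=O)OC)[C@@H]2OC(=O)C[C@@H]12.[Li+] | intermediate (not isolated)
18 | methyl 2-[(3aS,4S,6R,7S,7aR)-4-ethenyl-4-methyl-2-oxo-6-[(triethylsilyl)oxy]octahydro-1-benzofuran-7-yl]acetate | C=C[C@]1(C)C[C@@H](O[Si](CC)(CC)CC)[C@@H](CC(=O)OC)[C@@H]2OC(=O)C[C@@H]12 | intermediate
19 | dilithium bis-enolate of 18 (lactone and ester) | C=C[C@]1(C)C[C@@H](O[Si](CC)(CC)CC)[C@@H](C=C([O-])OC)[C@@H]2OC([O-])=C[C@@H]12.[Li+].[Li+] | intermediate (not isolated)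
20 | bis(dimethylaminomethyl) derivative of 18 (at C4 and C11; epimer mixture) | C=C[C@]1(C)C[C@@H](O[Si](CC)(CC)CC)[C@@H](C(CN(C)C)C(=O)OC)[C@@H]2OC(=O)C(CN(C)C)[C@@H]12 | intermediate (not isolated)
21 | bis(trimethylammoniomethyl) diiodide from 20 | C=C[C@]1(C)C[C@@H](O[Si](CC)(CC)CC)[C@@H](C(C[N+](C)(C)C)C(=O)OC)[C@@H]2OC(=O)C(C[N+](C)(C)C)[C@@H]12.[I-].[I-] | intermediate (not isolated)
22 | methyl 2-[(3aR,4S,6R,7S,7aR)-4-ethenyl-4-methyl-3-methylidene-2-oxo-6-[(triethylsilyl)oxy]octahydro-1-benzofuran-7-yl]prop-2-enoate | C=C[C@]1(C)C[C@@H](O[Si](CC)(CC)CC)[C@@H](C(=C)C(=O)OC)[C@@H]2OC(=O)C(=C)[C@@H]12 | intermediate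
23 | methyl 2-[(3aR,4S,6R,7R,7aR)-4-ethenyl-6-hydroxy-4-methyl-3-methylidene-2-oxooctahydro-1-benzofuran-7-yl]prop-2-enoate | C=C[C@]1(C)C[C@@H](O)[C@@H](C(=C)C(=O)OC)[C@@H]2OC(=O)C(=C)[C@@H]12 | intermediate
24 | methyl 2-[(3aR,4S,6R,7R,7aR)-4-ethenyl-4-methyl-3-methylidene-6-{[(2E)-2-methylbut-2-enoyl]oxy}-2-oxooctahydro-1-benzofuran-7-yl]prop-2-enoate | C=C[C@]1(C)C[C@@H](OC(=O)/C(C)=C/C)[C@@H](C(=C)C(=O)OC)[C@@H]2OC(=O)C(=C)[C@@H]12 | intermediate
25 | lithium carboxylate of the ring-opened 6-hydroxy 12-methyl ester (15,6-lactone opened) | C=C[C@]1(C)C[C@@H](OC(=O)/C(C)=C/C)[C@@H](C(=C)C(=O)OC)[C@H](O)[C@H]1C(=C)C(=O)[O-].[Li+] | intermediate (not isolated)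
26 | lithium salt of 27 | C=C[C@]1(C)C[C@@H](OC(=O)/C(C)=C/C)[C@H]2C(=C)C(=O)O[C@@H]2[C@H]1C(=C)C(=O)[O-].[Li+] | intermediate (not isolated)
27 | 2-[(3aR,4R,6S,7R,7aR)-6-ethenyl-6-methyl-3-methylidene-4-{[(2E)-2-methylbut-2-enoyl]oxy}-2-oxooctahydro-1-benzofuran-7-yl]prop-2-enoic acid | C=C[C@]1(C)C[C@@H](OC(=O)/C(C)=C/C)[C@H]2C(=C)C(=O)O[C@@H]2[C@H]1C(=C)C(=O)O | target

Total steps: 12. Longest linear sequence: 10 (steps 1–4 and 7–12).

Steps most likely to fail

Step 7 (Proposed new method). What may go wrong: the allylic acetate ionises before the acetal, so that 14 is allylated intermolecularly at the wrong carbon; the enol silane is lost by protodesilylation before ring closure; facial selectivity at C10 is low. The fallback makes the two bonds separately by known reactions, setting out from 9 and 14 and returning at 16. BF3·OEt2 (1.1 equiv) in CH2Cl2 at −78 °C, a cold NaHCO3 quench and an AcOH–H2O work-up should stop after the Mukaiyama-type addition and give methyl 3-{(2R,3S)-3-[(2Z)-4-(acetyloxy)but-2-en-2-yl]-5-oxooxolan-2-yl}-4-oxopentanoate F1. LiN(SiMe3)2 and Me3SiCl at −78 °C should turn its methyl ketone into the terminal enol silane 15, now isolated. A Tsuji–Trost cyclisation (Pd2(dba)3 2.5 mol %, PPh3, Bu4N[Ph3SiF2], THF, 23 °C), in which the fluoride-activated enol silane attacks the π-allyl complex at the tertiary terminus because only that gives a six-membered ring, followed by the HCl equilibration of step 7, should give 16.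

Step 12. What may go wrong: hydroxide attack on the newly formed 12,6-lactone or on the tiglate competes with opening of the 15,6-lactone, and re-lactonisation on acidification then scrambles the acyl partner of O6. The fallback moves the switch in front of the acylation, so that no tiglate is present and the bulky 8-silyloxy group shields the new lactone; it sets out from 22 and returns at 27. LiOH (1.0 equiv), THF–H2O, 0 °C, then HCl, should give 2-[(3aS,4R,6S,7R,7aR)-6-ethenyl-6-methyl-3-methylidene-2-oxo-4-[(triethylsilyl)oxy]octahydro-1-benzofuran-7-yl]prop-2-enoic acid F2. HF·pyridine should give 2-[(3aR,4R,6S,7R,7aR)-6-ethenyl-4-hydroxy-6-methyl-3-methylidene-2-oxooctahydro-1-benzofuran-7-yl]prop-2-enoic acid F3. (E)-2-Methylbut-2-enoyl chloride (2.2 equiv), Et3N and DMAP, then aq NaHCO3–THF to hydrolyse the mixed anhydride at C15, should give 27.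

Step 9. What may go wrong: incomplete double enolisation (the lactone α-carbon next to C5 is hindered) and retro-Mannich loss during quaternisation. The fallback uses aldol–dehydration in place of Mannich–elimination, setting out from 18 and returning at 22. LiN(i-Pr)2 (2.4 equiv), THF, −78 °C, then gaseous CH2O, should give the bis(hydroxymethyl) derivative of 18 F4. MsCl, Et3N, CH2Cl2, 0 °C should give the bis(methanesulfonate) of F4 F5, and DBU in toluene at 23 °C should eliminate both to 22.

Further compounds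
F1 | step 7 | methyl 3-{(2R,3S)-3-[(2Z)-4-(acetyloxy)but-2-en-2-yl]-5-oxooxolan-2-yl}-4-oxopentanoate (both C3 epimers) | COC(=O)CC([C@@H]1OC(=O)C[C@H]1/C(C)=C\COC(C)=O)C(C)=O
F2 | step 12 | 2-[(3aS,4R,6S,7R,7aR)-6-ethenyl-6-methyl-3-methylidene-2-oxo-4-[(triethylsilyl)oxy]octahydro-1-benzofuran-7-yl]prop-2-enoic acid | C=C[C@]1(C)C[C@@H](O[Si](CC)(CC)CC)[C@H]2C(=C)C(=O)O[C@@H]2[C@H]1C(=C)C(=O)O
F3 | step 12 | 2-[(3aR,4R,6S,7R,7aR)-6-ethenyl-4-hydroxy-6-methyl-3-methylidene-2-oxooctahydro-1-benzofuran-7-yl]prop-2-enoic acid | C=C[C@]1(C)C[C@@H](O)[C@H]2C(=C)C(=O)O[C@@H]2[C@H]1C(=C)C(=O)O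
F4 | step 9 | bis(hydroxymethyl) derivative of 18 (CH2OH at C4 and C11; epimer mixture) | C=C[C@]1(C)C[C@@H](O[Si](CC)(CC)CC)[C@@H](C(CO)C(=O)OC)[C@@H]2OC(=O)C(CO)[C@@H]12
F5 | step 9 | bis(methanesulfonate) of F4 | C=C[C@]1(C)C[C@@H](O[Si](CC)(CC)CC)[C@@H](C(COS(C)(=O)=O)C(=O)OC)[C@@H]2OC(=O)C(COS(C)(=O)=O)[C@@H]12
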